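# Proposed total synthesis of epicatechin-(4β→8)-epifisetinidol-(4β→8)-catechin (35)

## Analysis of the target

The target 35 is a linear flavan-3-ol trimer. Three 2-arylchromane units, each with a 3-OH and a catechol ring B, are joined by two diarylmethine bonds: C4 of the upper unit U to C8 of the middle unit M, and C4 of M to C8 of the terminal unit L. U is an epicatechin unit, M is a 5-deoxy unit of the epifisetinidol type whose ring A carries only the 7-OH, and L is (+)-catechin. There are eight stereocentres: (2R,3R,4R) in U, (2R,3R,4R) in M and (2R,3S) in L. In U and M the 2-aryl group and the 3-OH are cis (both α) and the bond from C4 to the next unit is β, trans to both; in L the 2-aryl group and the 3-OH are trans. The molecule has fourteen free hydroxyls, three of them in air-sensitive catechols, two interflavan bonds that ionise at C4 under acid, and benzylic ether centres at C2, so the skeleton has to be assembled perbenzylated and unveiled last under neutral conditions. The usual coupling of a C4 cation with a nucleophilic ring A does not fit unit M: a 7-oxy-5-deoxy ring is less nucleophilic than a phloroglucinol ring and reacts mainly at C6, not at the crowded C8 between O1 and the 7-oxygen, and its own C4 lacks the 5-oxygen that eases activation. The strategy rests on the position of C4: in U (and likewise in M) it lies between the oxygen-bearing C3 and the ring-A carbon C4a, which is ortho to O1 (and to the C5 oxygen in U) and para to the C7 oxygen. At the C3 ketone level, removing C4 with its aryl substituent leaves a 2-arylbenzofuran-3(2H)-one and an aryl–CH unit, so each interflavan carbon can be introduced as the carbon of an aryldiazomethane.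

## Retrosynthetic reasoning

**Protecting groups and C3 of unit M.** Target 35 is traced back to the tridecabenzyl ether 34, so that the last step is a neutral hydrogenolysis. The axial 3α-hydroxyl of unit M in 34 is derived by SN2 inversion from the equatorial alcohol 32, and 32 by hydride reduction from ketone 31. The ketone is chosen because it is what the ring-forming step delivers, and because hydride should enter anti to the pseudoaxial C4 aryl group, so that one inversion corrects C3.

**Ring C of unit M.** In 31 the bonds C3–C4 and C4–C4a of unit M are cut, which leads to the 2-arylbenzofuranone 22 and the diazo compound 30. The carbon that becomes C4 of M is already bound to C8 of the catechin ring in 30, so the M–L bond needs no electrophilic substitution. The forward reaction has to insert that carbon between the carbonyl and the ring-A carbon, place the catechin ring trans to the C2 aryl group, and select one configuration at the mobile C2 centre of 22.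

**The catechin partner.** Diazo compound 30 comes from aldehyde 28 through hydrazone 29. Aldehyde 28 is reached from bromide 26 by halogen–metal exchange and formylation, and 26 from catechin 23 through the benzyl ethers 24 and 25. Cutting at C8 of ring A uses its known preference for electrophilic bromination, and both stereocentres of unit L are taken unchanged from 23.

**The furanone on ring A of unit M.** Benzofuranone 22 is disconnected at the C2–aryl bond to 21 and aryl bromide 3 (ketone α-arylation). Ketone 21 is opened at the bond between the carbonyl and ring A to the aryloxyacetic acid 19, and this at the ether bond to phenol 17. The phenol oxygen becomes O1 of unit M, and the ring can close at only one position, ortho to that oxygen and para to the benzyloxy group.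

**From phenol 17 back to the first ketone.** Phenol 17 is the free form of the MOM ether 15. The 3-O-benzyl group of 15 is put on the axial alcohol 14, which comes by inversion from the equatorial alcohol 12, the reduction product of ketone 11. The order protects the configurationally labile ketone at once and gives unit U a 3-oxygen function that survives every later step.

**Key disconnection.** In 11 the bonds C3–C4 and C4–C4a of unit U are cut, giving the 2-arylbenzofuranone 4 and the diazo compound 10. The cut is made here because the bond from C4 of U to the carbon between the two oxygens of the resorcinol ring has the wrong regiochemistry for electrophilic substitution, whereas in 10 it is in place from the start. Both remaining bonds at C4, ring C and two stereocentres then arise in one step. The forward reaction must add a hindered diazo carbon to an electron-rich carbonyl, make the aryl carbon migrate and not C2, set C4, and resolve the mobile C2 centre.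

**The two partners.** Benzofuranone 4 comes from 2 and aryl bromide 3 by α-arylation, and 2 from the dihydroxy compound 1. Diazo compound 10 comes from aldehyde 8 through hydrazone 9. Aldehyde 8 is made by lithiation of 6 between its two oxygens (aryllithium 7) and formylation, and 6 from phenol 5.

## Alternatives that were turned down

**Alternative 1:** The disconnection is the O1–C8a bond of unit M in the fully assembled, protected skeleton. The precursor A2 is an open-chain secondary benzylic alcohol (the C2 hydroxyl of M) with a triflate on C8a. In the forward step Pd(OAc)2, a bulky di-tert-butyl(biaryl)phosphine and Cs2CO3 would join that hydroxyl to the triflate carbon and give the silyl-protected tridecabenzyl trimer A1.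
- For it: the closure leaves the C2–O bond intact, so none of the three stereocentres of M is touched. Intramolecular aryl etherification to chromans is an established reaction class. A1 is one desilylation and one hydrogenolysis from the target.
- Against it: the difficulty moves into A2, an acyclic C2/C3/C4 triad between three large aryl groups, whose C4 carries both the catechin ring and a doubly ortho-substituted aryl triflate. The disconnection does not say how that triad or either diarylmethine bond is made. In the coupling, a secondary alkoxide on palladium with a hydrogen at C2 can undergo β-hydride elimination to the aryl ketone and the reduced arene, oxidative addition into so hindered a triflate is slow, and carbonate can cleave the triflate at sulfur.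
- Comparison: Alternative 1 is safer for the stereochemistry of the ring closure. The chosen route instead forms ring C together with both C–C bonds at C4 from two simple partners and needs no acyclic stereocontrol, at the price of an untested catalytic step. Its step count to the trimer should be clearly lower.

**Alternative 2:** The disconnection is inside ring A of unit M, at the C4a–C5 bond. The precursor A4 is a 1,3-diketone with two masked aldehydes, bound through its central carbon to C4 of penta-O-benzylepicatechin. Dilute acid would free the aldehydes, and aldol condensation, dehydration and enolisation would aromatise the chain to the salicylaldehyde A3.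
- For it: unit U comes from natural epicatechin, so its C2 and C3 are free and the 4β bond follows from attack anti to the 3-benzyloxy group. The awkward attachment between the two ring oxygens arises by construction, because a 1,3-dicarbonyl compound reacts at its central carbon. A3 already carries the formyl carbon for ring C.
- Against it: the bond from C4 to the dicarbonyl carbon is as acid-labile as an interflavan bond, so the acid that unmasks the acetals can split A4 again. The aldol step competes with O-cyclisation to pyranones and with further condensation. The key step builds a benzene ring that can be bought, and ring C of M and the M–L bond remain unsolved.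
- Comparison: Alternative 2 is stronger on the stereochemistry of U, which needs neither an asymmetric catalyst nor an inversion at C3. The chosen route gets the same 2-substituted resorcinol pattern from a commercial arene by lithiation between the oxygens, and its key reaction also makes the second interflavan unit.

**Alternative 3:** Ring A of unit M is again the disconnection, now as a benzannulation. The precursor A6 is penta-O-benzylepicatechin with a triisopropylsiloxyethynyl group at C4β, and the four-carbon partner is cyclobutenone A7. Heating in toluene would open A7 to a vinylketene, which adds to the siloxyalkyne; ring opening, 6π closure and tautomerisation would give the mono-silylated resorcinol A5.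
- For it: the regiochemistry is fixed by the mechanism, and the two ring oxygens emerge differentiated (free OH for O1, silyl ether at C7), which is the same kind of intermediate as phenol 17. The conditions are neutral, and U again comes from the chiral pool with its 3-O-benzyl group in place.
- Against it: A6 requires a siloxyalkyne at a hindered, doubly activated C4, made through an alkynylation and an ynolate, and such ynol ethers are sensitive to acid and moisture. A7 is volatile, polymerises and must be made fresh. After A5, ring C of M and the M–L bond are still open, as in Alternative 2.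
- Comparison: Alternative 3 is at least as good for the stereochemistry of U and for differentiating the oxygens. The chosen route reaches phenol 17 with ordinary reagents and one risky catalytic step, and then uses the same step again for unit M.

Key step: step 7

**Remarks on the chemistry (assumptions).**
- α and β denote the faces of a flavan heterocycle in the usual sense; the 2-aryl group of every unit is α.
- "Penta-O-benzylepicatechin-4β-yl" stands for (2R,3R)-3,5,7-tris(benzyloxy)-2-[3,4-bis(benzyloxy)phenyl]chroman-4-yl with its free bond β.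
- "Penta-O-benzylcatechin-8-yl" stands for (2R,3S)-3,5,7-tris(benzyloxy)-2-[3,4-bis(benzyloxy)phenyl]chroman-8-yl.
- 3-(Benzyloxy)phenol 5 is taken as a commercial starting material, which avoids a statistical monobenzylation of resorcinol.
- The antipode of the tris(oxazoline) ligand that leads to the 2α,4β ketones is to be found by running both.

## Steps

Step 1
Reactants: 1 4,6-dihydroxybenzofuran-3(2H)-one
Product: 2 4,6-bis(benzyloxy)benzofuran-3(2H)-one
Conditions: BnBr (2.2 equiv), K2CO3, DMF, 60 °C
Reagents that add atoms: benzyl bromide, BrCc1ccccc1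
Why: Williamson etherification of both phenols; the chelated 4-OH needs mild heating, and carbonate is too weak a base to alkylate the far less acidic C2 methylene to a significant extent.

Step 2
Reactants: 2 4,6-bis(benzyloxy)benzofuran-3(2H)-one; 3 4-bromo-1,2-bis(benzyloxy)benzene
Product: 4 rac-4,6-bis(benzyloxy)-2-[3,4-bis(benzyloxy)phenyl]benzofuran-3(2H)-one
Conditions: Pd(OAc)2 (2 mol %), 2-dicyclohexylphosphino-2′,4′,6′-triisopropylbiphenyl (4 mol %), K3PO4, toluene, 90 °C, Ar
Reagents that add atoms: none
Why: Palladium-catalysed α-arylation of a ketone enolate (Buchwald–Hartwig type) forms the C2–aryl bond; the product is more acidic than 2 and rests as its enolate, which holds back a second arylation. The new C2 centre is racemic and is left so because it equilibrates through the enol; 4 is worked up and kept under argon since the enol autoxidises.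

Step 3
Reactants: 5 3-(benzyloxy)phenol
Product: 6 1-(benzyloxy)-3-(methoxymethoxy)benzene
Conditions: MOMCl, i-Pr2NEt, CH2Cl2, 0 °C → rt
Reagents that add atoms: chloromethyl methyl ether, COCCl
Why: O-alkylation of the phenol with the chloromethyl ether under amine base; the MOM group later directs lithiation and can be removed in the presence of benzyl ethers.

Step 4
Reactants: 6 1-(benzyloxy)-3-(methoxymethoxy)benzene
Product: 8 2-(benzyloxy)-6-(methoxymethoxy)benzaldehyde, via aryllithium 7 (not isolated)
Conditions: n-BuLi (1.1 equiv), THF, 0 °C; DMF, −78 → 0 °C; aq. NH4Cl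
Reagents that add atoms: N,N-dimethylformamide, CN(C)C=O
Why: Directed ortho-metalation: the proton between OMOM and OBn is the most acidic and both oxygens coordinate lithium, so 7 forms at that carbon and is formylated by DMF. The low temperature keeps deprotonation of the benzylic CH2 (Wittig rearrangement) in check.

Step 5
Reactants: 8 2-(benzyloxy)-6-(methoxymethoxy)benzaldehyde
Product: 9 (E)-[2-(benzyloxy)-6-(methoxymethoxy)benzylidene]hydrazine
Conditions: N2H4·H2O (10 equiv), EtOH, rt
Reagents that add atoms: hydrazine (as hydrate), NN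
Why: Condensation of the aldehyde with excess hydrazine gives the N-unsubstituted hydrazone; the excess suppresses azine formation.

Step 6
Reactants: 9 (E)-[2-(benzyloxy)-6-(methoxymethoxy)benzylidene]hydrazine
Product: 10 [2-(benzyloxy)-6-(methoxymethoxy)phenyl]diazomethane
Conditions: activated MnO2, Na2SO4, CH2Cl2, 0 °C, dark; cold filtrate used at once
Reagents that add atoms: none
Why: Dehydrogenation of an N-unsubstituted hydrazone to the diazoalkane by MnO2, a known route to aryldiazomethanes; the two ortho alkoxy groups shield the diazo carbon against dimerisation, and the solution is not stored.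

Step 7
Reactants: 4 rac-4,6-bis(benzyloxy)-2-[3,4-bis(benzyloxy)phenyl]benzofuran-3(2H)-one; 10 [2-(benzyloxy)-6-(methoxymethoxy)phenyl]diazomethane
Product: 11 (2R)-5,7-bis(benzyloxy)-2-[3,4-bis(benzyloxy)phenyl]-4β-[2-(benzyloxy)-6-(methoxymethoxy)phenyl]chroman-3-one
Conditions: Sc(OTf)3 (10 mol %), chiral tris(oxazoline) ligand (12 mol %), 4 Å MS, toluene/CH2Cl2, −78 → −40 °C, slow addition of 10 (1.5 equiv)
Reagents that add atoms: none
Why: Proposed new method: trivalent scandium held by the tris(oxazoline) ligand activates the C3 carbonyl of 4, the nucleophilic diazo carbon of 10 adds to it (C3–C4), and in the diazonium betaine the aryl carbon C3a (the later C4a), antiperiplanar to the leaving nitrogen, shifts to the diazo-derived carbon (C4–C4a); the closest known reaction type is the Sc(OTf)3-catalysed enantioselective homologation of cycloalkanones with aryldiazomethanes, a Tiffeneau–Demjanov-type carbon insertion not yet shown for benzofuran-3(2H)-ones. Ring C is thus formed by a 1,2-shift that enlarges the five-membered furanone to the six-membered ring, not by an end-to-end cyclisation. C4 is created in the addition–migration sequence and its configuration is set by the chiral scandium complex, which fixes the carbonyl face and the orientation of the diazo aryl group; the substrate supports this, because an aryl group at C4 next to the peri 5-benzyloxy group must stand pseudoaxial and then lies trans to a pseudoequatorial C2 aryl group. C2 is not formed here but is mobile in 4 through the enol, so the catalyst has to take one enantiomer of 4 faster than the other (dynamic kinetic resolution) to reach the (2R) series. The step needs migration of C3a in preference to C2, and C3a, ortho or para to three oxygens, is a far better migrating carbon than the inductively deactivated α-aryloxy carbon C2. It also needs carbonyl addition to win over epoxide formation and over O-benzylation of the enol of 4, which low temperature, the aprotic medium and slow addition of 10 are meant to secure. Because both α-centres of 11 can epimerise, the crude ketone goes straight into step 8.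

Step 8
Reactants: 11 (2R)-5,7-bis(benzyloxy)-2-[3,4-bis(benzyloxy)phenyl]-4β-[2-(benzyloxy)-6-(methoxymethoxy)phenyl]chroman-3-one
Product: 12 (2R,3S)-5,7-bis(benzyloxy)-2-[3,4-bis(benzyloxy)phenyl]-4β-[2-(benzyloxy)-6-(methoxymethoxy)phenyl]chroman-3-ol
Conditions: NaBH4, CeCl3·7H2O, THF/MeOH, −78 °C
Reagents that add atoms: none
Why: Luche-type 1,2-reduction: CeCl3 makes hydride transfer fast and the medium less basic, so the two α-centres should not epimerise. Hydride should enter from the α face, anti to the pseudoaxial 4β-aryl group, and give the equatorial 3β-alcohol (3S).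

Step 9
Reactants: 12 (2R,3S)-5,7-bis(benzyloxy)-2-[3,4-bis(benzyloxy)phenyl]-4β-[2-(benzyloxy)-6-(methoxymethoxy)phenyl]chroman-3-ol
Product: 14 (2R,3R)-5,7-bis(benzyloxy)-2-[3,4-bis(benzyloxy)phenyl]-4β-[2-(benzyloxy)-6-(methoxymethoxy)phenyl]chroman-3-ol, via 4-nitrobenzoate 13 (not isolated)
Conditions: 4-nitrobenzoic acid, PPh3, DIAD, toluene, 0 °C → rt; then K2CO3, MeOH/THF, rt
Reagents that add atoms: 4-nitrobenzoic acid, O=C(O)c1ccc(cc1)[N+](=O)[O-]
Why: Mitsunobu reaction: the 3β-oxyphosphonium ion is displaced by the carboxylate with inversion (SN2), which sets the axial 3α-oxygen (3R) that now stems from the acid. The backside of the equatorial C3–O bond is open because the 1,3-related ring atoms O1 and C4a carry no axial substituents, and an equatorial leaving group has no antiperiplanar hydrogen for elimination. Methanolysis in the same flask frees the alcohol.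

Step 10
Reactants: 14 (2R,3R)-5,7-bis(benzyloxy)-2-[3,4-bis(benzyloxy)phenyl]-4β-[2-(benzyloxy)-6-(methoxymethoxy)phenyl]chroman-3-ol
Product: 15 (2R,3R)-3,5,7-tris(benzyloxy)-2-[3,4-bis(benzyloxy)phenyl]-4β-[2-(benzyloxy)-6-(methoxymethoxy)phenyl]chromane
Conditions: NaH, BnBr, Bu4NI (cat.), DMF, 0 °C → rt
Reagents that add atoms: benzyl bromide, BrCc1ccccc1
Why: Williamson etherification of the alkoxide; the benzyl ether survives every later step and leaves in the final hydrogenolysis.

Step 11
Reactants: 15 (2R,3R)-3,5,7-tris(benzyloxy)-2-[3,4-bis(benzyloxy)phenyl]-4β-[2-(benzyloxy)-6-(methoxymethoxy)phenyl]chromane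
Product: 17 3-(benzyloxy)-2-(penta-O-benzylepicatechin-4β-yl)phenol, via trimethylsilyl ether 16 (not isolated)
Conditions: TMSOTf, 2,2′-bipyridyl, CH3CN/CH2Cl2, 0 °C → rt; then H2O
Reagents that add atoms: none
Why: Chemoselective cleavage of an aromatic MOM ether: the silyl triflate with the pyridine base turns it into the silyl ether 16 under buffered, non-protic conditions, and water then gives the phenol. Benzyl ethers and the acid-labile diarylmethine bond are not exposed to free acid.

Step 12
Reactants: 17 3-(benzyloxy)-2-(penta-O-benzylepicatechin-4β-yl)phenol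
Product: 19 [3-(benzyloxy)-2-(penta-O-benzylepicatechin-4β-yl)phenoxy]acetic acid, via ethyl ester 18 (not isolated)
Conditions: BrCH2CO2Et, K2CO3, DMF, rt; then LiOH, THF/H2O; 1 M HCl to pH 3
Reagents that add atoms: ethyl bromoacetate, CCOC(=O)CBr
Why: SN2 O-alkylation of the phenoxide by the α-bromo ester, then saponification in the same flask; no other site of 17 reacts with carbonate or hydroxide.

Step 13
Reactants: 19 [3-(benzyloxy)-2-(penta-O-benzylepicatechin-4β-yl)phenoxy]acetic acid
Product: 21 6-(benzyloxy)-7-(penta-O-benzylepicatechin-4β-yl)benzofuran-3(2H)-one, via acyl chloride 20 (not isolated)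
Conditions: (COCl)2, DMF (cat.), CH2Cl2, 0 °C; then SnCl4, CH2Cl2, −78 °C
Reagents that add atoms: none
Why: Intramolecular Friedel–Crafts acylation: the acylium ion from 20 attacks the only free position ortho to the ether oxygen, which is also para to the benzyloxy group, and closes the five-membered ketone ring. Low temperature and a short reaction time are meant to spare the benzyl ethers and the diarylmethine bond.

Step 14
Reactants: 21 6-(benzyloxy)-7-(penta-O-benzylepicatechin-4β-yl)benzofuran-3(2H)-one; 3 4-bromo-1,2-bis(benzyloxy)benzene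
Product: 22 6-(benzyloxy)-2-[3,4-bis(benzyloxy)phenyl]-7-(penta-O-benzylepicatechin-4β-yl)benzofuran-3(2H)-one
Conditions: Pd(OAc)2 (3 mol %), 2-dicyclohexylphosphino-2′,4′,6′-triisopropylbiphenyl (6 mol %), K3PO4, toluene, 90 °C, Ar
Reagents that add atoms: none
Why: The same palladium-catalysed ketone α-arylation as in step 2; the new C2 centre forms as both epimers, which interconvert through the enol and are used together.

Step 15
Reactants: 23 (+)-catechin
Product: 24 5,7,3′,4′-tetra-O-benzyl-(+)-catechin
Conditions: BnBr (4.4 equiv), K2CO3, DMF, rt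
Reagents that add atoms: benzyl bromide, BrCc1ccccc1
Why: Williamson etherification of the four phenols, which are far more acidic than the 3-OH, so that carbonate leaves the alcohol free.

Step 16
Reactants: 24 5,7,3′,4′-tetra-O-benzyl-(+)-catechin
Product: 25 3,5,7,3′,4′-penta-O-benzyl-(+)-catechin
Conditions: NaH, BnBr, DMF, 0 °C → rt
Reagents that add atoms: benzyl bromide, BrCc1ccccc1
Why: Alkoxide formation and benzylation of the remaining secondary alcohol.

Step 17
Reactants: 25 3,5,7,3′,4′-penta-O-benzyl-(+)-catechin
Product: 26 8-bromo-3,5,7,3′,4′-penta-O-benzyl-(+)-catechin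
Conditions: NBS, CH2Cl2, −78 °C → rt
Reagents that add atoms: N-bromosuccinimide, O=C1CCC(=O)N1Br
Why: Electrophilic aromatic bromination; in 3-O-protected tetra-O-benzyl flavan-3-ols the reagent attacks C8 of ring A in preference to C6 and to ring B.

Step 18
Reactants: 26 8-bromo-3,5,7,3′,4′-penta-O-benzyl-(+)-catechin
Product: 28 3,5,7,3′,4′-penta-O-benzyl-(+)-catechin-8-carbaldehyde, via aryllithium 27 (not isolated)
Conditions: n-BuLi, THF, −78 °C; DMF; aq. NH4Cl
Reagents that add atoms: N,N-dimethylformamide, CN(C)C=O
Why: Bromine–lithium exchange gives the aryllithium 27, which is formylated by DMF; C2 and C3 are not affected at −78 °C.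

Step 19
Reactants: 28 3,5,7,3′,4′-penta-O-benzyl-(+)-catechin-8-carbaldehyde
Product: 29 (E)-hydrazone of 3,5,7,3′,4′-penta-O-benzyl-(+)-catechin-8-carbaldehyde
Conditions: N2H4·H2O (10 equiv), EtOH/THF, 50 °C
Reagents that add atoms: hydrazine (as hydrate), NN
Why: Hydrazone formation as in step 5; the doubly ortho-substituted aldehyde needs mild warming.

Step 20
Reactants: 29 (E)-hydrazone of 3,5,7,3′,4′-penta-O-benzyl-(+)-catechin-8-carbaldehyde
Product: 30 (penta-O-benzylcatechin-8-yl)diazomethane
Conditions: activated MnO2, Na2SO4, CH2Cl2, 0 °C, dark; cold filtrate used at once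
Reagents that add atoms: none
Why: MnO2 dehydrogenation as in step 6; this diazo compound carries three donor oxygens on its ring and is used immediately as a cold solution.

Step 21
Reactants: 22 6-(benzyloxy)-2-[3,4-bis(benzyloxy)phenyl]-7-(penta-O-benzylepicatechin-4β-yl)benzofuran-3(2H)-one; 30 (penta-O-benzylcatechin-8-yl)diazomethane
Product: 31 (2R)-7-(benzyloxy)-2-[3,4-bis(benzyloxy)phenyl]-8-(penta-O-benzylepicatechin-4β-yl)-4β-(penta-O-benzylcatechin-8-yl)chroman-3-one
Conditions: Sc(OTf)3 (15 mol %), chiral tris(oxazoline) ligand (18 mol %), 4 Å MS, toluene/CH2Cl2, −78 → −40 °C, slow addition of 30 (1.5 equiv)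
Reagents that add atoms: none
Why: Proposed new method: the same Sc(OTf)3-catalysed insertion of an aryldiazomethane carbon between the carbonyl carbon and the ring-A carbon C3a of a 2-arylbenzofuran-3(2H)-one as in step 7, closest known in the enantioselective homologation of cycloalkanones with aryldiazomethanes; C3a is here para to the benzyloxy group and ortho to O1, which should still let it migrate ahead of the α-aryloxy carbon C2. The catalyst antipode is chosen so that the mobile C2 centre of 22 is drawn into the 2α-aryl series and the new C4 centre carries the catechin ring β, trans to the C2 aryl group, with the peri hydrogen H-5 favouring a pseudoaxial C4 aryl group. The stereocentres of unit U lie far from the reacting carbonyl.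

Step 22
Reactants: 31 (2R)-7-(benzyloxy)-2-[3,4-bis(benzyloxy)phenyl]-8-(penta-O-benzylepicatechin-4β-yl)-4β-(penta-O-benzylcatechin-8-yl)chroman-3-one
Product: 32 (2R,3S)-7-(benzyloxy)-2-[3,4-bis(benzyloxy)phenyl]-8-(penta-O-benzylepicatechin-4β-yl)-4β-(penta-O-benzylcatechin-8-yl)chroman-3-ol
Conditions: NaBH4, CeCl3·7H2O, THF/MeOH, −78 °C
Reagents that add atoms: none
Why: As in step 8; hydride should enter anti to the pseudoaxial 4β-aryl group of unit M and give the 3β-alcohol (3S). Any 3α-alcohol formed is 34 itself.

Step 23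
Reactants: 32 (2R,3S)-7-(benzyloxy)-2-[3,4-bis(benzyloxy)phenyl]-8-(penta-O-benzylepicatechin-4β-yl)-4β-(penta-O-benzylcatechin-8-yl)chroman-3-ol
Product: 34 (2R,3R)-7-(benzyloxy)-2-[3,4-bis(benzyloxy)phenyl]-8-(penta-O-benzylepicatechin-4β-yl)-4β-(penta-O-benzylcatechin-8-yl)chroman-3-ol, via 4-nitrobenzoate 33 (not isolated)
Conditions: 4-nitrobenzoic acid, PPh3, DIAD, toluene, 0 °C → rt; then K2CO3, MeOH/THF, rt
Reagents that add atoms: 4-nitrobenzoic acid, O=C(O)c1ccc(cc1)[N+](=O)[O-]
Why: Mitsunobu inversion as in step 9 at the only free hydroxyl, which sets the axial 3α-oxygen (3R) of unit M, followed by methanolysis of the ester.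

Step 24
Reactants: 34 (2R,3R)-7-(benzyloxy)-2-[3,4-bis(benzyloxy)phenyl]-8-(penta-O-benzylepicatechin-4β-yl)-4β-(penta-O-benzylcatechin-8-yl)chroman-3-ol
Product: 35 epicatechin-(4β→8)-epifisetinidol-(4β→8)-catechin
Conditions: H2 (1 atm), Pd(OH)2/C, THF/MeOH/H2O, rt
Reagents that add atoms: none
Why: Hydrogenolysis of all thirteen benzyl ethers under neutral conditions, which the interflavan bonds and the free catechols tolerate; no stereocentre is touched.

## Compound list

1 | 4,6-dihydroxybenzofuran-3(2H)-one | O=C1COc2cc(O)cc(O)c12 | starting material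
2 | 4,6-bis(benzyloxy)benzofuran-3(2H)-one | O=C1COc2cc(OCc3ccccc3)cc(OCc3ccccc3)c12 | intermediate
3 | 4-bromo-1,2-bis(benzyloxy)benzene | Brc1ccc(OCc2ccccc2)c(OCc2ccccc2)c1 | starting material
4 | rac-4,6-bis(benzyloxy)-2-[3,4-bis(benzyloxy)phenyl]benzofuran-3(2H)-one | O=C1C(c4ccc(OCc3ccccc3)c(OCc3ccccc3)c4)Oc2cc(OCc3ccccc3)cc(OCc3ccccc3)c12 | intermediate
5 | 3-(benzyloxy)phenol | Oc1cccc(OCc2ccccc2)c1 | starting material
6 | 1-(benzyloxy)-3-(methoxymethoxy)benzene | COCOc1cccc(OCc2ccccc2)c1 | intermediate
7 | [2-(benzyloxy)-6-(methoxymethoxy)phenyl]lithium | [Li]c1c(OCc2ccccc2)cccc1OCOC | intermediate (not isolated)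
8 | 2-(benzyloxy)-6-(methoxymethoxy)benzaldehyde | O=Cc1c(OCc2ccccc2)cccc1OCOC | intermediate
9 | (E)-[2-(benzyloxy)-6-(methoxymethoxy)benzylidene]hydrazine | N/N=C/c1c(OCc2ccccc2)cccc1OCOC | intermediate
10 | [2-(benzyloxy)-6-(methoxymethoxy)phenyl]diazomethane | [N-]=[N+]=Cc1c(OCc2ccccc2)cccc1OCOC | intermediate
11 | (2R)-5,7-bis(benzyloxy)-2-[3,4-bis(benzyloxy)phenyl]-4β-[2-(benzyloxy)-6-(methoxymethoxy)phenyl]chroman-3-one (2,4-trans) | O(Cc3ccccc3)c1cc(OCc3ccccc3)c2c(c1)O[C@H](c4ccc(OCc3ccccc3)c(OCc3ccccc3)c4)C(=O)[C@H]2c5c(OCc3ccccc3)cccc5OCOC | intermediate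
12 | (2R,3S)-5,7-bis(benzyloxy)-2-[3,4-bis(benzyloxy)phenyl]-4β-[2-(benzyloxy)-6-(methoxymethoxy)phenyl]chroman-3-ol (3β-OH; 2,3-trans-3,4-cis) | O(Cc3ccccc3)c1cc(OCc3ccccc3)c2c(c1)O[C@H](c4ccc(OCc3ccccc3)c(OCc3ccccc3)c4)[C@@H](O)[C@H]2c5c(OCc3ccccc3)cccc5OCOC | intermediate
13 | 3α-(4-nitrobenzoate) of 14 (2R,3R) | O(Cc3ccccc3)c1cc(OCc3ccccc3)c2c(c1)O[C@H](c4ccc(OCc3ccccc3)c(OCc3ccccc3)c4)[C@H](OC(=O)c5ccc(cc5)[N+](=O)[O-])[C@H]2c6c(OCc3ccccc3)cccc6OCOC | intermediate (not isolated)
14 | (2R,3R)-5,7-bis(benzyloxy)-2-[3,4-bis(benzyloxy)phenyl]-4β-[2-(benzyloxy)-6-(methoxymethoxy)phenyl]chroman-3-ol (3α-OH; 2,3-cis-3,4-trans) | O(Cc3ccccc3)c1cc(OCc3ccccc3)c2c(c1)O[C@H](c4ccc(OCc3ccccc3)c(OCc3ccccc3)c4)[C@H](O)[C@H]2c5c(OCc3ccccc3)cccc5OCOC | intermediate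
15 | (2R,3R)-3,5,7-tris(benzyloxy)-2-[3,4-bis(benzyloxy)phenyl]-4β-[2-(benzyloxy)-6-(methoxymethoxy)phenyl]chromane | O(Cc3ccccc3)c1cc(OCc3ccccc3)c2c(c1)O[C@H](c4ccc(OCc3ccccc3)c(OCc3ccccc3)c4)[C@H](OCc3ccccc3)[C@H]2c5c(OCc3ccccc3)cccc5OCOC | intermediate
16 | [3-(benzyloxy)-2-(penta-O-benzylepicatechin-4β-yl)phenoxy]trimethylsilane | O(Cc3ccccc3)c1cc(OCc3ccccc3)c2c(c1)O[C@H](c4ccc(OCc3ccccc3)c(OCc3ccccc3)c4)[C@H](OCc3ccccc3)[C@H]2c5c(OCc3ccccc3)cccc5O[Si](C)(C)C | intermediate (not isolated)
17 | 3-(benzyloxy)-2-(penta-O-benzylepicatechin-4β-yl)phenol | O(Cc3ccccc3)c1cc(OCc3ccccc3)c2c(c1)O[C@H](c4ccc(OCc3ccccc3)c(OCc3ccccc3)c4)[C@H](OCc3ccccc3)[C@H]2c5c(OCc3ccccc3)cccc5O | intermediate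
18 | ethyl [3-(benzyloxy)-2-(penta-O-benzylepicatechin-4β-yl)phenoxy]acetate | O(Cc3ccccc3)c1cc(OCc3ccccc3)c2c(c1)O[C@H](c4ccc(OCc3ccccc3)c(OCc3ccccc3)c4)[C@H](OCc3ccccc3)[C@H]2c5c(OCc3ccccc3)cccc5OCC(=O)OCC | intermediate (not isolated)
19 | [3-(benzyloxy)-2-(penta-O-benzylepicatechin-4β-yl)phenoxy]acetic acid | O(Cc3ccccc3)c1cc(OCc3ccccc3)c2c(c1)O[C@H](c4ccc(OCc3ccccc3)c(OCc3ccccc3)c4)[C@H](OCc3ccccc3)[C@H]2c5c(OCc3ccccc3)cccc5OCC(=O)O | intermediate
20 | [3-(benzyloxy)-2-(penta-O-benzylepicatechin-4β-yl)phenoxy]acetyl chloride | O(Cc3ccccc3)c1cc(OCc3ccccc3)c2c(c1)O[C@H](c4ccc(OCc3ccccc3)c(OCc3ccccc3)c4)[C@H](OCc3ccccc3)[C@H]2c5c(OCc3ccccc3)cccc5OCC(=O)Cl | intermediate (not isolated)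
21 | 6-(benzyloxy)-7-(penta-O-benzylepicatechin-4β-yl)benzofuran-3(2H)-one | O(Cc3ccccc3)c1cc(OCc3ccccc3)c2c(c1)O[C@H](c4ccc(OCc3ccccc3)c(OCc3ccccc3)c4)[C@H](OCc3ccccc3)[C@H]2c5c(OCc3ccccc3)ccc6C(=O)COc56 | intermediate
22 | 6-(benzyloxy)-2-[3,4-bis(benzyloxy)phenyl]-7-(penta-O-benzylepicatechin-4β-yl)benzofuran-3(2H)-one (both epimers at C2 of the furanone) | O(Cc3ccccc3)c1cc(OCc3ccccc3)c2c(c1)O[C@H](c4ccc(OCc3ccccc3)c(OCc3ccccc3)c4)[C@H](OCc3ccccc3)[C@H]2c5c(OCc3ccccc3)ccc6C(=O)C(c4ccc(OCc3ccccc3)c(OCc3ccccc3)c4)Oc56 | intermediate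
23 | (+)-catechin (2R,3S) | Oc1cc(O)c2c(c1)O[C@H](c1ccc(O)c(O)c1)[C@@H](O)C2 | starting material
24 | 5,7,3′,4′-tetra-O-benzyl-(+)-catechin | O(Cc3ccccc3)c1cc(OCc3ccccc3)c2c(c1)O[C@H](c4ccc(OCc3ccccc3)c(OCc3ccccc3)c4)[C@@H](O)C2 | intermediate
25 | 3,5,7,3′,4′-penta-O-benzyl-(+)-catechin | O(Cc3ccccc3)c1cc(OCc3ccccc3)c2c(c1)O[C@H](c4ccc(OCc3ccccc3)c(OCc3ccccc3)c4)[C@@H](OCc3ccccc3)C2 | intermediate
26 | 8-bromo-3,5,7,3′,4′-penta-O-benzyl-(+)-catechin | Brc7c(OCc3ccccc3)cc(OCc3ccccc3)c8c7O[C@H](c4ccc(OCc3ccccc3)c(OCc3ccccc3)c4)[C@@H](OCc3ccccc3)C8 | intermediate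
27 | (penta-O-benzylcatechin-8-yl)lithium | [Li]c7c(OCc3ccccc3)cc(OCc3ccccc3)c8c7O[C@H](c4ccc(OCc3ccccc3)c(OCc3ccccc3)c4)[C@@H](OCc3ccccc3)C8 | intermediate (not isolated)
28 | 3,5,7,3′,4′-penta-O-benzyl-(+)-catechin-8-carbaldehyde | O=Cc7c(OCc3ccccc3)cc(OCc3ccccc3)c8c7O[C@H](c4ccc(OCc3ccccc3)c(OCc3ccccc3)c4)[C@@H](OCc3ccccc3)C8 | intermediate
29 | (E)-hydrazone of 28 | N/N=C/c7c(OCc3ccccc3)cc(OCc3ccccc3)c8c7O[C@H](c4ccc(OCc3ccccc3)c(OCc3ccccc3)c4)[C@@H](OCc3ccccc3)C8 | intermediate
30 | (penta-O-benzylcatechin-8-yl)diazomethane | [N-]=[N+]=Cc7c(OCc3ccccc3)cc(OCc3ccccc3)c8c7O[C@H](c4ccc(OCc3ccccc3)c(OCc3ccccc3)c4)[C@@H](OCc3ccccc3)C8 | intermediate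
31 | (2R)-7-(benzyloxy)-2-[3,4-bis(benzyloxy)phenyl]-8-(penta-O-benzylepicatechin-4β-yl)-4β-(penta-O-benzylcatechin-8-yl)chroman-3-one (2,4-trans in unit M) | O(Cc3ccccc3)c1cc(OCc3ccccc3)c2c(c1)O[C@H](c4ccc(OCc3ccccc3)c(OCc3ccccc3)c4)[C@H](OCc3ccccc3)[C@H]2c5c(OCc3ccccc3)ccc6c5O[C@H](c4ccc(OCc3ccccc3)c(OCc3ccccc3)c4)C(=O)[C@H]6c7c(OCc3ccccc3)cc(OCc3ccccc3)c8c7O[C@H](c4ccc(OCc3ccccc3)c(OCc3ccccc3)c4)[C@@H](OCc3ccccc3)C8 | intermediate
32 | (2R,3S)-7-(benzyloxy)-2-[3,4-bis(benzyloxy)phenyl]-8-(penta-O-benzylepicatechin-4β-yl)-4β-(penta-O-benzylcatechin-8-yl)chroman-3-ol (3β-OH in unit M) | O(Cc3ccccc3)c1cc(OCc3ccccc3)c2c(c1)O[C@H](c4ccc(OCc3ccccc3)c(OCc3ccccc3)c4)[C@H](OCc3ccccc3)[C@H]2c5c(OCc3ccccc3)ccc6c5O[C@H](c4ccc(OCc3ccccc3)c(OCc3ccccc3)c4)[C@@H](O)[C@H]6c7c(OCc3ccccc3)cc(OCc3ccccc3)c8c7O[C@H](c4ccc(OCc3ccccc3)c(OCc3ccccc3)c4)[C@@H](OCc3ccccc3)C8 | intermediate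
33 | 3α-(4-nitrobenzoate) of 34 (unit M) | O(Cc3ccccc3)c1cc(OCc3ccccc3)c2c(c1)O[C@H](c4ccc(OCc3ccccc3)c(OCc3ccccc3)c4)[C@H](OCc3ccccc3)[C@H]2c5c(OCc3ccccc3)ccc6c5O[C@H](c4ccc(OCc3ccccc3)c(OCc3ccccc3)c4)[C@H](OC(=O)c9ccc(cc9)[N+](=O)[O-])[C@H]6c7c(OCc3ccccc3)cc(OCc3ccccc3)c8c7O[C@H](c4ccc(OCc3ccccc3)c(OCc3ccccc3)c4)[C@@H](OCc3ccccc3)C8 | intermediate (not isolated)
34 | (2R,3R)-7-(benzyloxy)-2-[3,4-bis(benzyloxy)phenyl]-8-(penta-O-benzylepicatechin-4β-yl)-4β-(penta-O-benzylcatechin-8-yl)chroman-3-ol (3α-OH in unit M; tridecabenzyl ether of 35) | O(Cc3ccccc3)c1cc(OCc3ccccc3)c2c(c1)O[C@H](c4ccc(OCc3ccccc3)c(OCc3ccccc3)c4)[C@H](OCc3ccccc3)[C@H]2c5c(OCc3ccccc3)ccc6c5O[C@H](c4ccc(OCc3ccccc3)c(OCc3ccccc3)c4)[C@H](O)[C@H]6c7c(OCc3ccccc3)cc(OCc3ccccc3)c8c7O[C@H](c4ccc(OCc3ccccc3)c(OCc3ccccc3)c4)[C@@H](OCc3ccccc3)C8 | intermediate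
35 | epicatechin-(4β→8)-epifisetinidol-(4β→8)-catechin; U (2R,3R,4R), M (2R,3R,4R), L (2R,3S) | Oc1cc(O)c2c(c1)O[C@H](c1ccc(O)c(O)c1)[C@H](O)[C@H]2c1c(O)ccc2c1O[C@H](c1ccc(O)c(O)c1)[C@H](O)[C@H]2c1c(O)cc(O)c2c1O[C@H](c1ccc(O)c(O)c1)[C@@H](O)C2 | target

## Step count and least certain steps

Total: 24 steps. Longest linear sequence: 16 steps (steps 3–14 and 21–24, from 5). The furanone branch from 1 (steps 1 and 2) and the catechin branch from 23 (steps 15–20) join at steps 7 and 21.

**Step 7 (key step).** Addition of the hindered diazo carbon to a carbonyl that is deactivated by two alkoxy donors and flanked by the peri benzyloxy group may be slow, so that the diazo compound decays to azine or stilbene first. Other ways of failure are migration of C2 instead of the aryl carbon, O-benzylation of the enol of 4, epoxide formation, weak facial control by the catalyst, racemisation of 4 too slow for a dynamic resolution, and epimerisation of the product before reduction.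

**Step 21.** The risks are those of step 7, with three additions: the migrating carbon has one donor oxygen fewer, the peri lock is only a hydrogen, and the catalyst has to prevail over any bias from unit U. Diazo compound 30 is also more electron-rich and may decompose before it adds.

**Step 9.** Activation of the hindered 3β-hydroxyl next to the pseudoaxial aryl group may be incomplete. The ring oxygen O1, antiperiplanar to the equatorial leaving group, may also participate, which would lead to ring contraction or to retention. The fallback replaces the one-pot redox condensation by a sulfonate displacement; it sets out from 12 and comes back at 14. Tf2O/pyridine at −20 °C gives the 3β-triflate F1. KNO2 in DMF displaces it with inversion to the 3α-nitrite F2, which is hydrolysed on work-up to 14.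

**Step 13.** The Lewis and protic acids of the acylation may ionise the diarylmethine bond between units U and M (retro-Friedel–Crafts), remove benzyl groups, or let the acylium ion attack the electron-rich ring A of another molecule. The fallback avoids acid altogether; it sets out from 17 and comes back at 21. Ortho-formylation (MgCl2, Et3N, paraformaldehyde) gives the salicylaldehyde F3. Dimethylsulfoxonium methylide (trimethylsulfoxonium iodide, NaH, DMSO) forms the epoxide, which the phenoxide opens in the flask to the 2,3-dihydrobenzofuran-3-ol F4. Dess–Martin periodinane oxidises F4 to 21.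

**Step 22.** Without a peri benzyloxy group the C4 aryl group of unit M is less firmly pseudoaxial, so the facial selectivity of hydride attack may be low, and 31 may epimerise before it is reduced. The fallback is a convergent handling and makes no new compound: the two C3 epimers are separated, the 3β-alcohol 32 goes through step 23, and the 3α-alcohol, which is 34, goes directly to step 24.

## Further compounds

F1 | step 9 | 3β-trifluoromethanesulfonate of 12 | O(Cc3ccccc3)c1cc(OCc3ccccc3)c2c(c1)O[C@H](c4ccc(OCc3ccccc3)c(OCc3ccccc3)c4)[C@@H](OS(=O)(=O)C(F)(F)F)[C@H]2c5c(OCc3ccccc3)cccc5OCOC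
F2 | step 9 | 3α-nitrite ester of 14 | O(Cc3ccccc3)c1cc(OCc3ccccc3)c2c(c1)O[C@H](c4ccc(OCc3ccccc3)c(OCc3ccccc3)c4)[C@H](ON=O)[C@H]2c5c(OCc3ccccc3)cccc5OCOC
F3 | step 13 | 4-(benzyloxy)-2-hydroxy-3-(penta-O-benzylepicatechin-4β-yl)benzaldehyde | O(Cc3ccccc3)c1cc(OCc3ccccc3)c2c(c1)O[C@H](c4ccc(OCc3ccccc3)c(OCc3ccccc3)c4)[C@H](OCc3ccccc3)[C@H]2c5c(OCc3ccccc3)ccc(C=O)c5O
F4 | step 13 | 6-(benzyloxy)-7-(penta-O-benzylepicatechin-4β-yl)-2,3-dihydrobenzofuran-3-ol (C3 epimers of the furan ring) | O(Cc3ccccc3)c1cc(OCc3ccccc3)c2c(c1)O[C@H](c4ccc(OCc3ccccc3)c(OCc3ccccc3)c4)[C@H](OCc3ccccc3)[C@H]2c5c(OCc3ccccc3)ccc6C(O)COc56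
F0 | step 22 | none | none
A1 | alternative 1 | tridecabenzyl trimer with a 3-O-tert-butyldimethylsilyl ether in unit M | O(Cc3ccccc3)c1cc(OCc3ccccc3)c2c(c1)O[C@H](c4ccc(OCc3ccccc3)c(OCc3ccccc3)c4)[C@H](OCc3ccccc3)[C@H]2c5c(OCc3ccccc3)ccc6c5O[C@H](c4ccc(OCc3ccccc3)c(OCc3ccccc3)c4)[C@H](O[Si](C)(C)C(C)(C)C)[C@H]6c7c(OCc3ccccc3)cc(OCc3ccccc3)c8c7O[C@H](c4ccc(OCc3ccccc3)c(OCc3ccccc3)c4)[C@@H](OCc3ccccc3)C8
A2 | alternative 1 | open-chain precursor of A1: aryl triflate at C8a of unit M with the free C2 hydroxyl | O(Cc3ccccc3)c1cc(OCc3ccccc3)c2c(c1)O[C@H](c4ccc(OCc3ccccc3)c(OCc3ccccc3)c4)[C@H](OCc3ccccc3)[C@H]2c5c(OCc3ccccc3)ccc(c5OS(=O)(=O)C(F)(F)F)[C@H](c7c(OCc3ccccc3)cc(OCc3ccccc3)c8c7O[C@H](c4ccc(OCc3ccccc3)c(OCc3ccccc3)c4)[C@@H](OCc3ccccc3)C8)[C@@H](O[Si](C)(C)C(C)(C)C)[C@H](O)c4ccc(OCc3ccccc3)c(OCc3ccccc3)c4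
A3 | alternative 2 | 2,4-dihydroxy-3-(penta-O-benzylepicatechin-4β-yl)benzaldehyde | O(Cc3ccccc3)c1cc(OCc3ccccc3)c2c(c1)O[C@H](c4ccc(OCc3ccccc3)c(OCc3ccccc3)c4)[C@H](OCc3ccccc3)[C@H]2c5c(O)ccc(C=O)c5O
A4 | alternative 2 | 1,1,7,7-tetramethoxy-4-(penta-O-benzylepicatechin-4β-yl)heptane-3,5-dione | O(Cc3ccccc3)c1cc(OCc3ccccc3)c2c(c1)O[C@H](c4ccc(OCc3ccccc3)c(OCc3ccccc3)c4)[C@H](OCc3ccccc3)[C@H]2C(C(=O)CC(OC)OC)C(=O)CC(OC)OC
A5 | alternative 3 | 2-(penta-O-benzylepicatechin-4β-yl)-3-(triisopropylsilyloxy)phenol | O(Cc3ccccc3)c1cc(OCc3ccccc3)c2c(c1)O[C@H](c4ccc(OCc3ccccc3)c(OCc3ccccc3)c4)[C@H](OCc3ccccc3)[C@H]2c5c(O[Si](C(C)C)(C(C)C)C(C)C)cccc5O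
A6 | alternative 3 | 3,5,7,3′,4′-penta-O-benzyl-4β-(triisopropylsilyloxyethynyl)epicatechin | O(Cc3ccccc3)c1cc(OCc3ccccc3)c2c(c1)O[C@H](c4ccc(OCc3ccccc3)c(OCc3ccccc3)c4)[C@H](OCc3ccccc3)[C@H]2C#CO[Si](C(C)C)(C(C)C)C(C)C
A7 | alternative 3 | cyclobut-2-en-1-one | O=C1C=CC1
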